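The synthesis rests on the N–C19 bond of the nine-membered ring E. C18, the methyl-bearing carbon next to N–CH2, is made the central carbon of a 2-substituted allyl unit whose CH2 termini (C19, C20) are equivalent, so a palladium π-allyl intermediate can be captured by the ring D lactam nitrogen at either end with the same result. One operation thus forms N–C19, closes ring E across piperidinone ring D and leaves a C18=C20 methylidene for the final directed hydrogenation. The precursor is the tetracyclic secondary lactam (rings A–D) carrying C21 acetate and, on C5, a chain ending in a (2R)-silyloxy 2-methylidene allylic methyl carbonate.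

Key step: step 25

Locants (target numbering, used for every compound): C1 lactam carbonyl; N; C7 (NCH2)–C6–C12–C11–C10=C9; C8 quaternary (bonded to C1, C9, C13, C5); C13–C14 (CO2Me = C22)–C15–C16–C17–C10; C5 quaternary (bonded to C8, C6, C21H2OAc, C4); C4–C3–C2(OH)–C18(C20)–C19–N. Ring A: C8, C13, C14, C15, C9. Ring B: C9, C10, C17, C16, C15. Ring C: C8, C9, C10, C11, C12, C6, C5. Ring D: C8, C1, N, C7, C6, C5. Ring E: N, C19, C18, C2, C3, C4, C5, C8, C1. Target configuration: 2R, 5R, 6S, 8R, 14R, 15R, 18R.

Assumption: compounds 1, 2, 8 and 13 are taken as purchasable (2 and 8 as solutions in THF).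

Step 1
Reactants: 1 3-bromocyclopent-2-en-1-one; 2 (4-ethoxy-4-oxobutyl)zinc bromide
Product: 3 ethyl 4-(3-oxocyclopent-1-en-1-yl)butanoate
Conditions: Pd(PPh3)4 (3 mol %), THF, 25→50 °C
Reagents that add atoms: none
Why: Negishi coupling: the β-bromoenone adds readily to zerovalent palladium and the ester-tolerant primary alkylzinc transmetalates, which should place the C11–C12–C6–C5 chain on C10.

Step 2
Reactants: 3 ethyl 4-(3-oxocyclopent-1-en-1-yl)butanoate
Product: 5 ethyl 4-(2-bromo-3-oxocyclopent-1-en-1-yl)butanoate, via dibromide 4 (not isolated)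
Conditions: Br2, CH2Cl2, 0 °C; then Et3N, 0→25 °C
Reagents that add atoms: bromine, BrBr
Why: α-Bromination of an enone by bromine addition and E1cB loss of HBr should give the vinyl bromide that later serves as the C9 handle.

Step 3
Reactants: 5 ethyl 4-(2-bromo-3-oxocyclopent-1-en-1-yl)butanoate
Product: 6 ethyl 4-[(3S)-2-bromo-3-hydroxycyclopent-1-en-1-yl]butanoate
Conditions: (R)-1-methyl-3,3-diphenyltetrahydro-1H,3H-pyrrolo[1,2-c][1,3,2]oxazaborole (20 mol %), BH3·SMe2, THF, −20 °C; then MeOH
Reagents that add atoms: none
Why: Corey–Bakshi–Shibata reduction: the brominated alkenyl side of the ketone acts as the large group, so the (R)-oxazaborolidine should deliver hydride to the face that gives the (S)-carbinol, the future C15.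

Step 4
Reactants: 6 ethyl 4-[(3S)-2-bromo-3-hydroxycyclopent-1-en-1-yl]butanoate
Product: 7 ethyl 4-[(3S)-2-bromo-3-(tert-butyldimethylsilyloxy)cyclopent-1-en-1-yl]butanoate
Conditions: TBSCl, imidazole, DMF, 25 °C
Reagents that add atoms: tert-butyldimethylsilyl chloride, C[Si](C)(Cl)C(C)(C)C
Why: Silylation of a secondary alcohol masks the C15 oxygen so that it can neither lactonise onto the C1 ester nor ionise under palladium in steps 5 and 6.

Step 5
Reactants: 7 ethyl 4-[(3S)-2-bromo-3-(tert-butyldimethylsilyloxy)cyclopent-1-en-1-yl]butanoate; 8 (2-ethoxy-2-oxoethyl)zinc bromide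
Product: 9 ethyl 4-[(3S)-3-(tert-butyldimethylsilyloxy)-2-(2-ethoxy-2-oxoethyl)cyclopent-1-en-1-yl]butanoate
Conditions: Pd[P(t-Bu)3]2 (5 mol %), THF, 50 °C
Reagents that add atoms: none
Why: Palladium-catalysed coupling of a Reformatsky reagent with a vinyl bromide (Negishi-type enolate alkenylation) should attach C8 and the C1 ester to C9 while the chain ester and the silyl ether stay intact.

Step 6
Reactants: 9 ethyl 4-[(3S)-3-(tert-butyldimethylsilyloxy)-2-(2-ethoxy-2-oxoethyl)cyclopent-1-en-1-yl]butanoate
Product: 10 ethyl (3S)-3-(tert-butyldimethylsilyloxy)-5-oxo-1,2,3,4,5,6,7,8-octahydroazulene-4-carboxylate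
Conditions: KOt-Bu (2.2 equiv), THF, 0→25 °C; then aq. HCl
Reagents that add atoms: none
Why: Dieckmann condensation: the allylic, more acidic C8–H2 is deprotonated and acylated by the C5 ester, which should close seven-membered ring C under thermodynamic control by the conjugated β-keto ester enolate.

Step 7
Reactants: 10 ethyl (3S)-3-(tert-butyldimethylsilyloxy)-5-oxo-1,2,3,4,5,6,7,8-octahydroazulene-4-carboxylate
Product: 12 ethyl (3S)-3-(methoxycarbonyloxy)-5-oxo-1,2,3,4,5,6,7,8-octahydroazulene-4-carboxylate, via alcohol 11 (not isolated)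
Conditions: HF·pyridine, pyridine–THF, 0 °C; then ClCO2Me, 0 °C
Reagents that add atoms: methyl chloroformate, COC(Cl)=O
Why: Desilylation followed at once by chloroformate acylation of the secondary alcohol should give the allylic carbonate before the γ-hydroxy ester can lactonise, and C15 is not touched.

Step 8
Reactants: 12 ethyl (3S)-3-(methoxycarbonyloxy)-5-oxo-1,2,3,4,5,6,7,8-octahydroazulene-4-carboxylate; 13 methyl 2-chloroprop-2-enoate
Product: 14 tricyclic α-chloro keto diester (rings A–C; CO2Et on C8; C5 ketone; Cl and CO2Me on C14 as both epimers; H15 cis to the C8 ester)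
Conditions: Pd(PPh3)4 (10 mol %), THF, 60 °C
Reagents that add atoms: none
Why: Palladium-catalysed [3+2] annulation of a 2-(acylmethyl)allyl carbonate with an acrylate (Tsuji–Trost ionisation, Michael addition, Tsuji–Trost ring closure): ionisation anti to the carbonate gives a π-allyl zwitterion whose C8 enolate adds to the acrylate and whose new α-chloro ester enolate closes on C15, both away from palladium, so ring A forms cis-fused and C8 and C15 follow from the C15–O configuration.

Step 9
Reactants: 14 tricyclic α-chloro keto diester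
Product: 15 tricyclic keto diester (rings A–C; H14 and H15 cis to the C8 ester; 8R 14R 15R)
Conditions: SmI2 (2.5 equiv), THF–MeOH, −78 °C
Reagents that add atoms: none
Why: Reductive dehalogenation of an α-chloro ester with SmI2 gives a samarium enolate that methanol should protonate at C14 on the less hindered face (that of H15, away from C16 and the C5 branch), which sets 14R with CO2Me cis to C16.

Step 10
Reactants: 15 tricyclic keto diester
Product: 16 C6-methylidene tricyclic keto diester
Conditions: (CH2O)n, N-methylanilinium trifluoroacetate, THF, reflux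
Reagents that add atoms: formaldehyde (from paraformaldehyde), C=O
Why: Mannich-type α-methylenation: because C8 is quaternary the ketone enolises only towards C6, so condensation with formaldehyde should give the C6 methylidene enone.

Step 11
Reactants: 16 C6-methylidene tricyclic keto diester
Product: 18 keto lactam (rings A–D; C5 ketone bridging C8 and C6; lactam N–H), via amino ketone 17 (not isolated)
Conditions: NH3 (7 M in MeOH), 0→65 °C, sealed tube
Reagents that add atoms: ammonia, N
Why: Aza-Michael addition then lactamisation: C6 epimerises next to the ketone and only the epimer with CH2NH2 cis to the C8 ester can close the six-membered lactam, so ring D forms and the C6 configuration is fixed by the ring closure.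

Step 12
Reactants: 18 keto lactam
Product: 19 C5-methoxymethylidene lactam (methyl enol ether C5=C21; E/Z mixture)
Conditions: MeOCH2PPh3Cl (4 equiv), KN(SiMe3)2 (3.8 equiv), THF, 0→50 °C
Reagents that add atoms: (methoxymethyl)triphenylphosphonium chloride, COC[P+](c1ccccc1)(c1ccccc1)c1ccccc1.[Cl-]
Why: Wittig olefination: the bridging C5 ketone cannot enolise and is more electrophilic than the ester, so the methoxymethylidene ylide should convert it into the enol ether (the salt is kept in excess over base to protect C14).

Step 13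
Reactants: 19 C5-methoxymethylidene lactam
Product: 22 C5-quaternary aldehyde (C21 formyl; C4–C3=C2 allyl on the lactam side; 5R), via mixed acetal 20 (not isolated), via allyl enol ether 21 (not isolated)
Conditions: allyl alcohol (10 equiv), propionic acid (cat.), xylene, 140 °C
Reagents that add atoms: prop-2-en-1-ol, OCC=C
Why: Acid-catalysed enol ether exchange followed by Claisen rearrangement: the allyl group should migrate to C5 across the face over the planar lactam bridge, which is less shielded than the face over ring C, so C4 ends up syn to N and the formyl carbon C21 anti (5R).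

Step 14
Reactants: 22 C5-quaternary aldehyde
Product: 23 C21 primary alcohol (allyl on C5)
Conditions: NaBH4, MeOH, 0 °C
Reagents that add atoms: none
Why: Borohydride reduction is chemoselective for the aldehyde over the methyl ester and the lactam.

Step 15
Reactants: 23 C21 primary alcohol
Product: 24 C21 acetate (allyl on C5)
Conditions: Ac2O, pyridine, 4-(dimethylamino)pyridine (cat.), CH2Cl2, 25 °C
Reagents that add atoms: acetic anhydride, CC(=O)OC(C)=O
Why: Acylation of a primary alcohol should install the acetate of the target, and the weakly nucleophilic lactam nitrogen should not compete.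

Step 16
Reactants: 24 C21 acetate
Product: 26 C2 primary alcohol (3-hydroxypropyl on C5; C21 acetate), via alkylborane 25 (not isolated)
Conditions: 9-BBN, THF, 0→25 °C; then H2O2, aq. NaOAc, 0 °C
Reagents that add atoms: 9-borabicyclo[3.3.1]nonane, B1C2CCCC1CCC2 (boron stays in 25 only); hydrogen peroxide, OO
Why: Anti-Markovnikov hydroboration–oxidation: 9-BBN adds to the monosubstituted alkene but not to the tetrasubstituted C9=C10, and buffered peroxide spares the acetate.

Step 17
Reactants: 26 C2 primary alcohol
Product: 27 C2 aldehyde (3-oxopropyl on C5; C21 acetate; rings A–D; lactam N–H)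
Conditions: Dess–Martin periodinane, NaHCO3, CH2Cl2, 25 °C
Reagents that add atoms: none
Why: Dess–Martin oxidation should stop at the aldehyde under buffered, non-epimerising conditions.

Step 18
Reactants: 28 2-bromoprop-2-en-1-ol
Product: 29 1-{[(2-bromoprop-2-en-1-yl)oxy]methyl}-4-methoxybenzene
Conditions: NaH, 4-methoxybenzyl chloride, n-Bu4NI (cat.), THF, 0→25 °C
Reagents that add atoms: 4-methoxybenzyl chloride, COc1ccc(CCl)cc1
Why: Williamson etherification gives a PMB ether that resists β-elimination from the vinyl metal and can later be removed oxidatively next to a silyl ether.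

Step 19
Reactants: 27 C2 aldehyde; 29 1-{[(2-bromoprop-2-en-1-yl)oxy]methyl}-4-methoxybenzene
Product: 30 C2 allylic alcohols (both C2 epimers; C18=C20 methylidene; C19 PMB ether)
Conditions: CrCl2 (6 equiv), NiCl2 (2 mol %), DMF–DMSO, 25 °C
Reagents that add atoms: none
Why: Nozaki–Hiyama–Kishi coupling: the vinylchromium reagent adds only to the aldehyde, so the lactam N–H, ester and acetate should survive, and C2 forms without control.

Step 20
Reactants: 30 C2 allylic alcohols
Product: 31 C2 enone (C2 ketone conjugated to C18=C20; C19 PMB ether)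
Conditions: Dess–Martin periodinane, NaHCO3, CH2Cl2, 0→25 °C
Reagents that add atoms: none
Why: Dess–Martin oxidation removes the uncontrolled C2 centre and gives the enone for reagent-controlled reduction.

Step 21
Reactants: 31 C2 enone
Product: 32 (2R)-allylic alcohol (C19 PMB ether)
Conditions: (S)-1-methyl-3,3-diphenyltetrahydro-1H,3H-pyrrolo[1,2-c][1,3,2]oxazaborole (50 mol %), catecholborane, toluene, −78 °C
Reagents that add atoms: none
Why: Corey–Bakshi–Shibata 1,2-reduction: with the 1,1-disubstituted alkenyl group as the large substituent, the (S)-oxazaborolidine should give the (2R)-alcohol.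

Step 22
Reactants: 32 (2R)-allylic alcohol
Product: 33 (2R)-tert-butyldimethylsilyl ether (C19 PMB ether)
Conditions: TBSOTf, 2,6-lutidine, CH2Cl2, −78 °C
Reagents that add atoms: tert-butyldimethylsilyl trifluoromethanesulfonate, C[Si](C)(OS(=O)(=O)C(F)(F)F)C(C)(C)C
Why: Silyl triflate silylation protects the secondary allylic alcohol, and any O-silylation of the lactam should be lost on aqueous work-up.

Step 23
Reactants: 33 (2R)-tert-butyldimethylsilyl ether
Product: 34 C19 primary allylic alcohol ((2R)-silyl ether)
Conditions: DDQ, CH2Cl2–pH 7 buffer, 0 °C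
Reagents that add atoms: none
Why: Oxidative cleavage of the PMB ether by DDQ should free only the primary alcohol, since the silyl ether is inert.

Step 24
Reactants: 34 C19 primary allylic alcohol
Product: 35 secondary lactam allylic methyl carbonate (cyclisation precursor)
Conditions: ClCO2Me, pyridine, CH2Cl2, 0 °C
Reagents that add atoms: methyl chloroformate, COC(Cl)=O
Why: Acylation of the primary allylic alcohol with a chloroformate gives the carbonate leaving group for the ring closure.

Step 25
Reactants: 35 secondary lactam allylic methyl carbonate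
Product: 36 exo-methylidene azonane lactam (rings A–E; 2-silyloxy; C18=C20)
Conditions: Pd2(dba)3·CHCl3 (10 mol %), 1,4-bis(diphenylphosphino)butane (25 mol %), THF, 0.002 M, 65 °C, slow addition
Reagents that add atoms: none
Why: Zerovalent palladium ionises the allylic methyl carbonate with loss of CO2 and methoxide, the methoxide deprotonates the lactam, and the amidate attacks a CH2 terminus of the cationic π-allyl unit on the face away from palladium to form N–C19 (intramolecular Tsuji–Trost N-allylation). The closest known reaction type is palladium-catalysed allylic amidation of lactams, together with medium-ring π-allyl closures by carbon and sulfonamide nucleophiles. Ring E closes as a nine-membered ring by bond formation at an allyl terminus with the central carbon C18 kept in the ring, which leaves C18=C20 exocyclic. No stereocentre is formed, and C2 (already 2R, as its silyl ether) is not touched. The step needs N- over O-allylation and cyclisation over oligomerisation: O-allyl imidate formation is reversible under the catalyst so the N-allyl lactam should accumulate, the two allyl termini are equivalent so regiochemistry cannot err, and rigid ring D holds N and the C5 chain on one side so that closure can compete at high dilution. Ester, acetate and silyl ether should be inert to these near-neutral conditions.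

Step 26
Reactants: 36 exo-methylidene azonane lactam
Product: 37 (2R)-allylic alcohol of the pentacycle
Conditions: n-Bu4NF, AcOH, THF, 25 °C
Reagents that add atoms: none
Why: Fluoride desilylation buffered with acetic acid should free the C2 hydroxyl without acetate cleavage or migration.

Step 27
Reactants: 37 (2R)-allylic alcohol of the pentacycle
Product: 38 target CNP0296366.1
Conditions: [Rh(nbd)(dppb)]BF4 (5 mol %), H2 (50 bar), CH2Cl2, 25 °C
Reagents that add atoms: none
Why: Hydroxyl-directed hydrogenation with a cationic rhodium bisphosphine catalyst: coordination of the C2 hydroxyl should deliver hydrogen to the face of C18=C20 syn to the C2–O bond, giving H18 cis and the methyl group trans to OH on ring E (18R), while the tetrasubstituted C9=C10 is not reduced.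

Compound list
1 | 3-bromocyclopent-2-en-1-one | O=C1C=C(Br)CC1 | starting material
2 | (4-ethoxy-4-oxobutyl)zinc bromide | CCOC(=O)CCC[Zn]Br | starting material
3 | ethyl 4-(3-oxocyclopent-1-en-1-yl)butanoate | CCOC(=O)CCCC1=CC(=O)CC1 | intermediate
4 | ethyl 4-(1,2-dibromo-3-oxocyclopentyl)butanoate (trans dibromide, racemic) | CCOC(=O)CCCC1(Br)C(Br)C(=O)CC1 | intermediate
5 | ethyl 4-(2-bromo-3-oxocyclopent-1-en-1-yl)butanoate | CCOC(=O)CCCC1=C(Br)C(=O)CC1 | intermediate
6 | ethyl 4-[(3S)-2-bromo-3-hydroxycyclopent-1-en-1-yl]butanoate | CCOC(=O)CCCC1=C(Br)[C@@H](O)CC1 | intermediate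
7 | ethyl 4-[(3S)-2-bromo-3-(tert-butyldimethylsilyloxy)cyclopent-1-en-1-yl]butanoate | CCOC(=O)CCCC1=C(Br)[C@@H](O[Si](C)(C)C(C)(C)C)CC1 | intermediate
8 | (2-ethoxy-2-oxoethyl)zinc bromide | CCOC(=O)C[Zn]Br | starting material
9 | ethyl 4-[(3S)-3-(tert-butyldimethylsilyloxy)-2-(2-ethoxy-2-oxoethyl)cyclopent-1-en-1-yl]butanoate | CCOC(=O)CCCC1=C(CC(=O)OCC)[C@@H](O[Si](C)(C)C(C)(C)C)CC1 | intermediate
10 | ethyl (3S)-3-(tert-butyldimethylsilyloxy)-5-oxo-1,2,3,4,5,6,7,8-octahydroazulene-4-carboxylate (azulene C3 = C15, C4 = C8, C5 = C5; C8 epimers and enol) | CCOC(=O)C1C(=O)CCCC2=C1[C@@H](O[Si](C)(C)C(C)(C)C)CC2 | intermediate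
11 | ethyl (3S)-3-hydroxy-5-oxo-1,2,3,4,5,6,7,8-octahydroazulene-4-carboxylate | CCOC(=O)C1C(=O)CCCC2=C1[C@@H](O)CC2 | intermediate
12 | ethyl (3S)-3-(methoxycarbonyloxy)-5-oxo-1,2,3,4,5,6,7,8-octahydroazulene-4-carboxylate | CCOC(=O)C1C(=O)CCCC2=C1[C@@H](OC(=O)OC)CC2 | intermediate
13 | methyl 2-chloroprop-2-enoate | COC(=O)C(Cl)=C | starting material
14 | tricyclic α-chloro keto diester (rings A–C; CO2Et on C8; C5 ketone; Cl and CO2Me on C14, both epimers; 8R, 15S) | COC(=O)C1(Cl)C[C@]2(C(=O)OCC)C(=O)CCCC3=C2[C@@H]1CC3 | intermediate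
15 | tricyclic keto diester (rings A–C; 8R, 14R, 15R) | COC(=O)[C@@H]1C[C@]2(C(=O)OCC)C(=O)CCCC3=C2[C@@H]1CC3 | intermediate
16 | C6-methylidene tricyclic keto diester | COC(=O)[C@@H]1C[C@]2(C(=O)OCC)C(=O)C(=C)CCC3=C2[C@@H]1CC3 | intermediate
17 | C6-aminomethyl keto diester (epimer with CH2NH2 cis to the C8 ester) | COC(=O)[C@@H]1C[C@]2(C(=O)OCC)C(=O)[C@@H](CN)CCC3=C2[C@@H]1CC3 | intermediate
18 | keto lactam (rings A–D; C5 ketone bridging C8 and C6; lactam N–H) | COC(=O)[C@@H]1C[C@@]23C(=O)NC[C@@H](CCC5=C2[C@@H]1CC5)C3=O | intermediate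
19 | C5-methoxymethylidene lactam (E/Z mixture at C5=C21) | COC(=O)[C@@H]1C[C@@]23C(=O)NC[C@@H](CCC5=C2[C@@H]1CC5)C3=COC | intermediate
20 | C21 methyl allyl acetal (C5–H; epimer mixture at C5 and C21) | COC(=O)[C@@H]1C[C@@]23C(=O)NC[C@@H](CCC5=C2[C@@H]1CC5)C3C(OC)OCC=C | intermediate
21 | C5-(allyloxymethylidene) lactam (allyl enol ether) | COC(=O)[C@@H]1C[C@@]23C(=O)NC[C@@H](CCC5=C2[C@@H]1CC5)C3=COCC=C | intermediate
22 | C5-quaternary aldehyde (C21 formyl; allyl C4–C3=C2; 5R) | COC(=O)[C@@H]1C[C@@]23C(=O)NC[C@@H](CCC5=C2[C@@H]1CC5)[C@]3(C=O)CC=C | intermediate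
23 | C21 primary alcohol (allyl on C5) | COC(=O)[C@@H]1C[C@@]23C(=O)NC[C@@H](CCC5=C2[C@@H]1CC5)[C@]3(CO)CC=C | intermediate
24 | C21 acetate (allyl on C5) | COC(=O)[C@@H]1C[C@@]23C(=O)NC[C@@H](CCC5=C2[C@@H]1CC5)[C@]3(COC(C)=O)CC=C | intermediate
25 | B-alkyl-9-BBN adduct (boron on C2) | COC(=O)[C@@H]1C[C@@]23C(=O)NC[C@@H](CCC5=C2[C@@H]1CC5)[C@]3(COC(C)=O)CCCB6C7CCCC6CCC7 | intermediate
26 | C2 primary alcohol (3-hydroxypropyl on C5) | COC(=O)[C@@H]1C[C@@]23C(=O)NC[C@@H](CCC5=C2[C@@H]1CC5)[C@]3(COC(C)=O)CCCO | intermediate
27 | C2 aldehyde (3-oxopropyl on C5; C21 acetate) | COC(=O)[C@@H]1C[C@@]23C(=O)NC[C@@H](CCC5=C2[C@@H]1CC5)[C@]3(COC(C)=O)CCC=O | intermediate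
28 | 2-bromoprop-2-en-1-ol | OCC(Br)=C | starting material
29 | 1-{[(2-bromoprop-2-en-1-yl)oxy]methyl}-4-methoxybenzene | COc1ccc(COCC(Br)=C)cc1 | intermediate
30 | C2 allylic alcohols (both C2 epimers; C19 PMB ether) | COC(=O)[C@@H]1C[C@@]23C(=O)NC[C@@H](CCC5=C2[C@@H]1CC5)[C@]3(COC(C)=O)CCC(O)C(=C)COCc6ccc(OC)cc6 | intermediate
31 | C2 enone (C19 PMB ether) | COC(=O)[C@@H]1C[C@@]23C(=O)NC[C@@H](CCC5=C2[C@@H]1CC5)[C@]3(COC(C)=O)CCC(=O)C(=C)COCc6ccc(OC)cc6 | intermediate
32 | (2R)-allylic alcohol (C19 PMB ether) | COC(=O)[C@@H]1C[C@@]23C(=O)NC[C@@H](CCC5=C2[C@@H]1CC5)[C@]3(COC(C)=O)CC[C@@H](O)C(=C)COCc6ccc(OC)cc6 | intermediate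
33 | (2R)-tert-butyldimethylsilyl ether (C19 PMB ether) | COC(=O)[C@@H]1C[C@@]23C(=O)NC[C@@H](CCC5=C2[C@@H]1CC5)[C@]3(COC(C)=O)CC[C@@H](O[Si](C)(C)C(C)(C)C)C(=C)COCc6ccc(OC)cc6 | intermediate
34 | C19 primary allylic alcohol ((2R)-silyl ether) | COC(=O)[C@@H]1C[C@@]23C(=O)NC[C@@H](CCC5=C2[C@@H]1CC5)[C@]3(COC(C)=O)CC[C@@H](O[Si](C)(C)C(C)(C)C)C(=C)CO | intermediate
35 | secondary lactam allylic methyl carbonate (cyclisation precursor) | COC(=O)[C@@H]1C[C@@]23C(=O)NC[C@@H](CCC5=C2[C@@H]1CC5)[C@]3(COC(C)=O)CC[C@@H](O[Si](C)(C)C(C)(C)C)C(=C)COC(=O)OC | intermediate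
36 | exo-methylidene azonane lactam (rings A–E; 2-silyloxy) | COC(=O)[C@@H]1C[C@@]23C(=O)N4C[C@@H](CCC5=C2[C@@H]1CC5)[C@]3(COC(C)=O)CC[C@@H](O[Si](C)(C)C(C)(C)C)C(=C)C4 | intermediate
37 | (2R)-allylic alcohol of the pentacycle | COC(=O)[C@@H]1C[C@@]23C(=O)N4C[C@@H](CCC5=C2[C@@H]1CC5)[C@]3(COC(C)=O)CC[C@@H](O)C(=C)C4 | intermediate
38 | CNP0296366.1 | COC(=O)[C@@H]1C[C@@]23C(=O)N4C[C@@H](CCC5=C2[C@@H]1CC5)[C@]3(COC(C)=O)CC[C@@H](O)[C@H](C)C4 | target

Total step count: 27. Longest linear sequence: 26 steps (steps 1–17 and 19–27, from 1 to 38).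

Steps most likely to fail

Step 25. The lactam amidate is a sluggish nucleophile for a nine-membered closure, so intermolecular N-allylation (oligomerisation) or base-induced collapse of the π-allyl unit to a diene may outrun cyclisation. The fallback sets out from 34 and avoids palladium: Appel bromination (CBr4, PPh3) gives allylic bromide F1. Deprotonation of the lactam with NaH in THF–DMF at high dilution then lets the amidate displace bromide directly. SN2 and SN2' attack give the same ring because the two CH2 groups of the allyl unit are equivalent, and the route is rejoined at 36.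

Step 8. The π-allyl zwitterion may close through enolate oxygen or allylate a second molecule before it adds to the acrylate, and the tetrasubstituted alkene may ionise slowly. The fallback sets out from 12 and makes the two C–C bonds separately. Conjugate addition of 12 to methyl 2-(phenylsulfonyl)prop-2-enoate under catalytic K2CO3, with no palladium present, gives sulfonyl ester F2. Pd(PPh3)4 then closes ring A by intramolecular allylic alkylation with the soft α-sulfonyl ester carbanion, giving tricyclic sulfone F3; the C8 epimers should converge through reversible conjugate addition. SmI2 in THF–MeOH removes the sulfonyl group with protonation on the H15 face, and the route is rejoined at 15.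

Step 27. Facial selectivity may be poor or reversed if ring E holds the C2–O bond over the other face of C18=C20 in the reactive conformer, and the allylic alcohol may isomerise to the ketone. The fallback sets out from 36 and relies on steric rather than directing control. Hydrogenation of the silyl ether over Pt/C in EtOAc should add hydrogen anti to the bulky silyloxy group, the complementary facial preference, to give saturated silyl ether F4. Desilylation (n-Bu4NF, AcOH) then gives 38.

Further compounds
F1 | step 25 | allylic bromide (C19–Br; (2R)-silyl ether; lactam N–H) | COC(=O)[C@@H]1C[C@@]23C(=O)NC[C@@H](CCC5=C2[C@@H]1CC5)[C@]3(COC(C)=O)CC[C@@H](O[Si](C)(C)C(C)(C)C)C(=C)CBr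
F2 | step 8 | conjugate adduct of 12 with methyl 2-(phenylsulfonyl)prop-2-enoate (C8 quaternary, epimers; allylic carbonate retained) | CCOC(=O)C1(CC(C(=O)OC)S(=O)(=O)c3ccccc3)C(=O)CCCC2=C1[C@@H](OC(=O)OC)CC2
F3 | step 8 | tricyclic C14 phenylsulfonyl keto diester (rings A–C; C14 epimers) | COC(=O)C1(S(=O)(=O)c4ccccc4)C[C@]2(C(=O)OCC)C(=O)CCCC3=C2[C@@H]1CC3
F4 | step 27 | tert-butyldimethylsilyl ether of 38 | COC(=O)[C@@H]1C[C@@]23C(=O)N4C[C@@H](CCC5=C2[C@@H]1CC5)[C@]3(COC(C)=O)CC[C@@H](O[Si](C)(C)C(C)(C)C)[C@H](C)C4
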